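## The problem

Target **24** is a C2-symmetric cyclobutane with one carbocycle, no ring fusion and six stereocentres. C1 and C2 each carry a carboxyl group esterified by the secondary hydroxyl of (R)-3-(3,4-dihydroxyphenyl)lactic acid, and C3 and C4 each carry a 3,4-dihydroxyphenyl ring. Around the ring the substituents are C1/C2 trans, C2/C3 cis, C3/C4 trans and C4/C1 cis (all four ring carbons R), so each ester stands cis to the aryl group next to it. This is the least stable diastereomer with trans aryl groups; the all-trans isomer lies downhill by epimerisation at C1 and C2, both α to carbonyl groups. C1 and C2 must therefore be set late, under kinetic control, and must not meet base afterwards. C3 and C4 are configurationally stable once sp3, can be set early, and are the only centres placed to direct C1 and C2; the two arm stereocentres are remote and are best bought. The fragile groups are four catechols, two ester links to an α-hydroxy acid, electron-rich arenes, and on the way any 3,4-diarylcyclobutene, which can open conrotatorily. The enabling feature is that C1 and C2 are adjacent ring carbons each bearing a carboxyl carbon: bridged by a sulfonyl group in a thiolane 1,1-dioxide (its C2 and C5), each is doubly acidified. Halogenation, 1,3-closure and loss of SO2 can then forge the C1–C2 bond as an alkene under mild base while the trans C3/C4 pair looks on.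

## Retrosynthesis

**24 ⇒ 23.** The last operation removes ten benzyl groups from **23** (eight aryl ethers, two arm esters). Benzyl is preferred to methyl, acetal or silyl protection because it leaves by neutral hydrogenolysis, which touches neither the ester links nor the epimerisable C1/C2 centres, and because the same group masks the arm carboxyls. The forward step asks only that the cyclobutane and the non-benzylic alkyl C–O bonds survive.

**23 ⇒ 20 + 22.** **23** is cut at its two acyl–oxygen bonds into diacid **20** and two molecules of hydroxy ester **22**, which is one alkylation step from the commercial salt **21**. Attaching the arms earlier would expose their α-hydrogen and acyloxy group to the enolate, sulfide and hydroxide steps. A trans-1,2-diacid cannot close to a cyclic anhydride, so both carboxyls react independently. The forward reaction must acylate a hindered secondary alcohol without epimerising C1/C2; the C–O bond of **22** is not broken, so its (R) centre is carried through.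

**20 ⇒ 19 ⇒ 18.** **20** comes from di-tert-butyl ester **19** by acidolysis, and **19** from cyclobutene **18** by adding hydrogen to C1 and C2. Syn hydrogenation could only give the cis diester and equilibration would give the all-trans isomer. The hydrogens must therefore arrive one at a time under kinetic control, each on the face away from the aryl group on the adjacent carbon, which calls for an electron-transfer reduction with a metal-bound proton source. tert-Butyl esters are chosen because acid removes them, and C1/C2 cannot enolise in acid. **18** is simpler by two stereocentres.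

**18 ⇒ 15 (key).** The C1=C2 bond of **18** is cut with insertion of SO2, giving thiolane 1,1-dioxide **15**: a Ramberg–Bäcklund ring contraction. The neighbouring cuts are a [2+2] union of two cinnamates, which offers no hold on the cis ester/aryl relation, and direct 4-exo-tet alkylation within dibromide **12**, which needs strong base and competes with E2 toward the benzylic hydrogens. Through the sulfone the new bond forms in a 3-exo-tet step between two carbons already held 1,3 in a five-membered ring, with mild base at or below 0 °C, and SO2 loss makes it irreversible. The forward reaction must halogenate once, close faster than it halogenates again, and leave C3/C4 alone; the configuration at C2/C5 of **15** is irrelevant.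

**15 ⇒ 13 ⇒ 12 ⇒ 10.** **15** is the S,S-dioxide of thiolane **13**. Cutting both C–S bonds of **13** leads to α,α′-dibromide **12** and an inorganic sulfide, and removing the bromines leads to adipate **10**. This is the classical way from adipates to thiolane-2,5-dicarboxylates, and it makes no stereochemical demand. The bromination must avoid free-enolate side reactions (Dieckmann closure, 4-exo alkylation), hence silyl ketene acetals.

**10 ⇒ 9 ⇒ 7 ⇒ 6.** **10** is the ester of diacid **9**, released from bis-imide **7**. **7** is cut at its central C3–C4 bond into two molecules of cinnamoyl imide **6**: a reductive β,β-hydrodimerisation. This one C–C bond creates both aryl-bearing stereocentres; with an oxazolidinone on each half the face of each β-carbon is controlled, and like combination gives one C2-symmetric enantiomer. The neighbour, hydrodimerisation of an achiral ester followed by resolution, discards half the material and is kept in reserve. The forward reaction must couple and not merely reduce, and the enolates must be protonated before they attack an imide carbonyl.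

**6 ⇒ 3 + 4; 3 ⇒ 1.** **6** is cut at the N–acyl bond into cinnamic acid **3** and (R)-oxazolidinone **4**; **3** is the two-carbon homologue of aldehyde **1** by Knoevenagel–Doebner condensation. **1**, **4** and **21** are commercial.

## Roads not taken

**Alternative 1:** The cut is at the two ring–aryl bonds. The trans-1,2-dicarboxamide **A2**, bearing a quinolin-8-yl group on each nitrogen, is arylated twice with aryl iodide **A3** under Pd(OAc)2/AgOAc to give **A1**.
- Merits: each amide guides palladium through a five-membered palladacycle to the methylene C–H cis to itself, so each aryl enters cis to the neighbouring carbonyl, and because the amides are trans the aryls come out trans. That is exactly the relative configuration of **24**, fixed by geometry and not by a kinetic protonation. In this respect the road is better than the chosen one, and it is shorter, since the ring is bought.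
- Weak points: the second arylation must occur next to the first aryl group. Both aminoquinoline amides must then be cleaved (N-acylation then hydroperoxide, or hot hydroxide) from carbonyls whose α-carbons epimerise toward the all-trans isomer. Silver is used in stoichiometric amount, and absolute configuration rests on a resolved diacid.
- Comparison: the chosen plan sets against it that its carboxyl groups are unveiled from tert-butyl esters by acid, with no base contact after C1/C2 are set, and that absolute configuration comes from an auxiliary-controlled C–C bond formation. It remains longer, and its step 10 is stereochemically less secure than the palladacycle.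

**Alternative 2:** The cut runs through the arene rings. The 3,4-diethynylcyclobutane **A5**, already carrying both protected arms, undergoes twofold cobalt-catalysed [4+2] addition (CoBr2(Ph2PCH2CH2PPh2), Zn, ZnI2) with diene **A6** to give **A4**, which is then dehydrogenated and desilylated.
- Merits: no electron-rich arene on the core until the end, and a convergent use of the arms.
- Weak points: **A5** contains the whole stereochemical problem of **24** (the same cis,trans,cis array, with propargylic positions added), and the road offers no way to it. Two cycloadditions must occur on adjacent hindered alkynes. Aromatisation needs an oxidant in the presence of benzyloxy-arenes and epimerisable centres, and two deprotection regimes are required.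
- Comparison: it is better in no respect except that four aryl benzyl ethers on the core are spared; the chosen plan solves ring and configuration instead of postponing them.

**Alternative 3:** The cut is at the two ester C–O bonds, made first instead of last. The lithium alkoxide of **22**, with a matched cinchona alkaloid, opens both rings of meso dianhydride **A8** to give **A7**.
- Merits: the four-membered ring with its cis,trans,cis pattern is bought, the arms go on at the start by anhydride opening without any epimerisable acyl activation, and **A7** is only two or three steps from commercial material against eleven to **20**. In brevity this road is clearly better.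
- Weak points: the second opening must choose the 1,2- over the 1,3-diester against a substrate-bound chiral nucleophile. The two free carboxyl groups of **A7** must then each be replaced by a catechol ring cis to the neighbouring ester. Decarboxylative arylation passes through a cyclobutyl radical, so the configuration bought with **A8** is lost at those carbons and must be re-won by face selection, with the arms already present.
- Comparison: the chosen plan fixes the aryl-bearing centres first, where they cannot epimerise, and leaves only the ester-bearing centres to kinetic control; it pays for this with length.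

Key step: step 9

Assumption: the hydrodimerisation of step 3 is taken to follow the chelated s-cis model of N-enoyl oxazolidinones (new bond at the β-carbon on the face opposite the C4 benzyl group), which calls for the (R)-auxiliary **4**; were the sense opposite, the (S)-auxiliary would be used and nothing else would change.

Remark: the aryl-bearing carbons are S in **7**–**10** and **12**–**18** and R from **19** on only because the ranking of their neighbours changes; no bond to them is touched after step 3.

## Route

Step 1
Reactants: 1 3,4-bis(benzyloxy)benzaldehyde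
Product: 3 (E)-3-[3,4-bis(benzyloxy)phenyl]prop-2-enoic acid, via arylidenemalonic acid 2 (not isolated)
Conditions: CH2(CO2H)2, pyridine, piperidine (cat.), 90 °C
Reagents that add atoms: malonic acid, OC(=O)CC(=O)O
Why: Knoevenagel–Doebner condensation; the arylidenemalonic acid decarboxylates in hot pyridine to the (E)-cinnamic acid, and aryl benzyl ethers are inert to these conditions.

Step 2
Reactants: 3 (E)-3-[3,4-bis(benzyloxy)phenyl]prop-2-enoic acid; 4 (R)-4-benzyl-1,3-oxazolidin-2-one
Product: 6 (R)-4-benzyl-3-[(E)-3-[3,4-bis(benzyloxy)phenyl]prop-2-enoyl]-1,3-oxazolidin-2-one, via mixed pivalic anhydride 5 (not isolated)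
Conditions: t-BuCOCl, Et3N, THF, −20 °C; then LiCl, 4, −20 °C → rt
Reagents that add atoms: none
Why: N-acylation of an oxazolidinone through a mixed pivalic anhydride, LiCl/Et3N activating the N–H; the hindered pivaloyl carbonyl steers attack to the cinnamoyl carbonyl and the E-alkene is untouched.

Step 3
Reactants: 6 (R)-4-benzyl-3-[(E)-3-[3,4-bis(benzyloxy)phenyl]prop-2-enoyl]-1,3-oxazolidin-2-one (two molecules)
Product: 7 (4R,4'R)-3,3'-[(3S,4S)-3,4-bis[3,4-bis(benzyloxy)phenyl]hexanedioyl]bis(4-benzyl-1,3-oxazolidin-2-one)
Conditions: SmI2 (1.1 equiv per enoyl group), t-BuOH, THF, −78 °C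
Reagents that add atoms: none
Why: Reductive β,β-hydrodimerisation of a cinnamoyl derivative by electron transfer; samarium chelates both imide carbonyls and holds each radical anion syn s-cis, so each β-carbon bonds on the face away from the benzyl group and like combination gives the C2-symmetric (3S,4S) dimer. The weak acid t-BuOH protonates the enolates after coupling without diverting the radical anion to simple reduction.

Step 4
Reactants: 7 (4R,4'R)-3,3'-[(3S,4S)-3,4-bis[3,4-bis(benzyloxy)phenyl]hexanedioyl]bis(4-benzyl-1,3-oxazolidin-2-one)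
Product: 9 (3S,4S)-3,4-bis[3,4-bis(benzyloxy)phenyl]hexanedioic acid, via diperoxy acid 8 (not isolated)
Conditions: LiOH, H2O2, THF–H2O, 0 °C; Na2SO3 (aq); then HCl (aq) to pH 2
Reagents that add atoms: hydrogen peroxide, OO
Why: Hydroperoxide cleavage of N-acyl oxazolidinones; LiOOH attacks the exocyclic carbonyl, sulfite reduces the peracid, and C3/C4 are not α to a carbonyl so they cannot epimerise; auxiliary 4 is recovered.

Step 5
Reactants: 9 (3S,4S)-3,4-bis[3,4-bis(benzyloxy)phenyl]hexanedioic acid
Product: 10 di-tert-butyl (3S,4S)-3,4-bis[3,4-bis(benzyloxy)phenyl]hexanedioate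
Conditions: Cl3CC(=NH)Ot-Bu, CH2Cl2–cyclohexane, rt
Reagents that add atoms: tert-butyl 2,2,2-trichloroacetimidate, CC(C)(C)OC(=N)C(Cl)(Cl)Cl
Why: tert-Butylation of a carboxylic acid by a trichloroacetimidate, the acid itself protonating the imidate, so no base is needed; tert-butyl esters resist enolate self-condensation, sulfide and hydroxide in steps 6–10 and leave under acid in step 11.

Step 6
Reactants: 10 di-tert-butyl (3S,4S)-3,4-bis[3,4-bis(benzyloxy)phenyl]hexanedioate
Product: 12 di-tert-butyl (3S,4S)-2,5-dibromo-3,4-bis[3,4-bis(benzyloxy)phenyl]hexanedioate (C2/C5 epimers), via bis(silyl ketene acetal) 11 (not isolated)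
Conditions: LiN(i-Pr)2, Me3SiCl, THF, −78 °C; then N-bromosuccinimide, −78 °C
Reagents that add atoms: N-bromosuccinimide, O=C1CCC(=O)N1Br
Why: α-Bromination of esters through their silyl ketene acetals; in-situ silylation keeps free enolate low, so neither Dieckmann closure nor 4-exo alkylation intervenes, and the reactive ketene acetal is brominated in preference to the arenes. The configuration at C2/C5 is immaterial.

Step 7
Reactants: 12 di-tert-butyl (3S,4S)-2,5-dibromo-3,4-bis[3,4-bis(benzyloxy)phenyl]hexanedioate
Product: 13 di-tert-butyl (3S,4S)-3,4-bis[3,4-bis(benzyloxy)phenyl]thiolane-2,5-dicarboxylate (C2/C5 epimers)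
Conditions: Na2S·9H2O, DMF–H2O, 0 °C → rt
Reagents that add atoms: sodium sulfide, [Na+].[Na+].[S-2]
Why: Double SN2 thioetherification (intermolecular, then 5-exo-tet), the standard conversion of α,α′-dibromoadipates into thiolane-2,5-dicarboxylates; α-bromo esters are excellent substrates for sulfur nucleophiles and the trans-diaryl unit holds the chain ends close.

Step 8
Reactants: 13 di-tert-butyl (3S,4S)-3,4-bis[3,4-bis(benzyloxy)phenyl]thiolane-2,5-dicarboxylate
Product: 15 di-tert-butyl (3S,4S)-3,4-bis[3,4-bis(benzyloxy)phenyl]thiolane-2,5-dicarboxylate 1,1-dioxide (C2/C5 epimers), via sulfoxide 14 (not isolated)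
Conditions: mCPBA (2.5 equiv), NaHCO3, CH2Cl2, 0 °C → rt
Reagents that add atoms: 3-chloroperoxybenzoic acid, O=C(OO)c1cccc(Cl)c1
Why: Peracid oxidation of a sulfide through the sulfoxide to the sulfone; sulfur is far more nucleophilic than the alkoxy-arenes, and the cold buffered medium prevents sulfoxide elimination.

Step 9
Reactants: 15 di-tert-butyl (3S,4S)-3,4-bis[3,4-bis(benzyloxy)phenyl]thiolane-2,5-dicarboxylate 1,1-dioxide
Product: 18 di-tert-butyl (3S,4S)-3,4-bis[3,4-bis(benzyloxy)phenyl]cyclobut-1-ene-1,2-dicarboxylate, via α-bromo sulfone 16 (not isolated), via episulfone 17 (not isolated)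
Conditions: KOH/Al2O3, BrCF2CF2Br (added slowly), CH2Cl2–t-BuOH, −10 → 0 °C; filtered cold
Reagents that add atoms: none
Why: Halogenative Ramberg–Bäcklund reaction (base plus a positive-halogen donor acting on the sulfone itself), the reaction type known for contracting thiolane 1,1-dioxides to cyclobutenes. KOH on alumina removes the hydrogen at C2, flanked by sulfonyl and ester, and the carbanion takes bromine from BrCF2CF2Br, which collapses to tetrafluoroethene and bromide and so releases no carbene that a stabilised carbanion could trap; this gives α-bromo sulfone 16. Deprotonation at C5 and 1,3-displacement of bromide with inversion (3-exo-tet) closes episulfone 17; this one bond is both the third bond of the thiirane dioxide and the C1–C2 bond of the four-membered carbocycle, which thus arises as the second ring of a 5-thiabicyclo[2.1.0]pentane. Cheletropic loss of SO2 from 17 leaves the C1=C2 double bond of 18 and makes the contraction irreversible. No stereocentre is created: C2 and C5 of 15 both end sp2 whatever their configuration, and because the trans-diaryl unit is C2-symmetric the two faces on which the episulfone can form are equivalent. The step needs ring closure to outrun a second bromination at C5, which its intramolecular nature and slow addition of the bromine donor to excess base should secure, and it needs C3/C4 to stay intact, which holds in 15 because these carbons carry no acidifying group. In 18 the C3/C4 hydrogens are γ to the esters and the ring can open conrotatorily, so the solid base is filtered off cold and 18 is reduced at once.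

Step 10
Reactants: 18 di-tert-butyl (3S,4S)-3,4-bis[3,4-bis(benzyloxy)phenyl]cyclobut-1-ene-1,2-dicarboxylate
Product: 19 di-tert-butyl (1R,2R,3R,4R)-3,4-bis[3,4-bis(benzyloxy)phenyl]cyclobutane-1,2-dicarboxylate
Conditions: SmI2 (2.5 equiv), H2O, THF, −78 °C
Reagents that add atoms: none
Why: Conjugate reduction of an ene-1,2-diester by electron transfer (SmI2–H2O), a stepwise anti addition of two hydrogens. Samarium-bound water protonates the radical anion at C1 on the face away from the C4 aryl group; after the second electron transfer the samarium enolate at C2 stays chelated to the C1 ester carbonyl, so its water delivers the proton on the face of the C1 ester, which is also the face away from the larger C3 aryl group. Both esters should thus end cis to the neighbouring aryl and trans to each other (1R,2R), under kinetic control and with no base present afterwards.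

Step 11
Reactants: 19 di-tert-butyl (1R,2R,3R,4R)-3,4-bis[3,4-bis(benzyloxy)phenyl]cyclobutane-1,2-dicarboxylate
Product: 20 (1R,2R,3R,4R)-3,4-bis[3,4-bis(benzyloxy)phenyl]cyclobutane-1,2-dicarboxylic acid
Conditions: CF3CO2H, Et3SiH, CH2Cl2, 0 °C
Reagents that add atoms: none
Why: Acidolysis of tert-butyl esters (loss of the tert-butyl cation); Et3SiH reduces the cation before it can alkylate the benzyloxy-arenes, aryl benzyl ethers survive cold CF3CO2H, and C1/C2 do not enolise in acid.

Step 12
Reactants: 21 sodium (R)-3-(3,4-dihydroxyphenyl)-2-hydroxypropanoate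
Product: 22 benzyl (R)-3-[3,4-bis(benzyloxy)phenyl]-2-hydroxypropanoate
Conditions: BnBr (3.3 equiv), K2CO3, DMF, rt
Reagents that add atoms: benzyl bromide, BrCc1ccccc1
Why: Williamson etherification of both phenols and SN2 alkylation of the carboxylate; carbonate does not deprotonate the secondary hydroxyl, which stays free, and the stereocentre is not involved.

Step 13
Reactants: 20 (1R,2R,3R,4R)-3,4-bis[3,4-bis(benzyloxy)phenyl]cyclobutane-1,2-dicarboxylic acid; 22 benzyl (R)-3-[3,4-bis(benzyloxy)phenyl]-2-hydroxypropanoate (two molecules)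
Product: 23 bis[(R)-1-(benzyloxy)-3-[3,4-bis(benzyloxy)phenyl]-1-oxopropan-2-yl] (1R,2R,3R,4R)-3,4-bis[3,4-bis(benzyloxy)phenyl]cyclobutane-1,2-dicarboxylate
Conditions: EDC·HCl, DMAP (cat.), CH2Cl2, 0 °C → rt
Reagents that add atoms: none
Why: Steglich esterification (carbodiimide with DMAP as acyl-transfer catalyst); the trans-diacid cannot form a cyclic anhydride so each carboxyl is acylated separately, and the C–O bond of 22 is not broken so its (R) centre is retained. Low temperature and substoichiometric DMAP limit enolisation at C1/C2.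

Step 14
Reactants: 23 bis[(R)-1-(benzyloxy)-3-[3,4-bis(benzyloxy)phenyl]-1-oxopropan-2-yl] (1R,2R,3R,4R)-3,4-bis[3,4-bis(benzyloxy)phenyl]cyclobutane-1,2-dicarboxylate
Product: 24 bis[(R)-1-carboxy-2-(3,4-dihydroxyphenyl)ethyl] (1R,2R,3R,4R)-3,4-bis(3,4-dihydroxyphenyl)cyclobutane-1,2-dicarboxylate
Conditions: H2 (1 atm), Pd/C, THF–MeOH, rt, under argon on work-up
Reagents that add atoms: none
Why: Hydrogenolysis of eight aryl benzyl ethers and two benzyl esters in one neutral operation; the cyclobutane and the non-benzylic ester C–O bonds are not cleaved, and no base reaches C1/C2.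

## Compound list

1 | 3,4-bis(benzyloxy)benzaldehyde | O=Cc1ccc(OCc2ccccc2)c(OCc2ccccc2)c1 | starting material
2 | 2-[3,4-bis(benzyloxy)benzylidene]propanedioic acid | OC(=O)C(=Cc1ccc(OCc2ccccc2)c(OCc2ccccc2)c1)C(=O)O | intermediate
3 | (E)-3-[3,4-bis(benzyloxy)phenyl]prop-2-enoic acid | O=C(O)/C=C/c1ccc(OCc2ccccc2)c(OCc2ccccc2)c1 | intermediate
4 | (R)-4-benzyl-1,3-oxazolidin-2-one | O=C1N[C@H](Cc2ccccc2)CO1 | starting material
5 | (E)-3-[3,4-bis(benzyloxy)phenyl]prop-2-enoic 2,2-dimethylpropanoic anhydride | CC(C)(C)C(=O)OC(=O)/C=C/c1ccc(OCc2ccccc2)c(OCc2ccccc2)c1 | intermediate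
6 | (R)-4-benzyl-3-[(E)-3-[3,4-bis(benzyloxy)phenyl]prop-2-enoyl]-1,3-oxazolidin-2-one | O=C(/C=C/c1ccc(OCc2ccccc2)c(OCc2ccccc2)c1)N1C(=O)OC[C@H]1Cc1ccccc1 | intermediate
7 | (4R,4'R)-3,3'-[(3S,4S)-3,4-bis[3,4-bis(benzyloxy)phenyl]hexanedioyl]bis(4-benzyl-1,3-oxazolidin-2-one) | O=C(C[C@H](c1ccc(OCc2ccccc2)c(OCc2ccccc2)c1)[C@@H](c1ccc(OCc2ccccc2)c(OCc2ccccc2)c1)CC(=O)N1C(=O)OC[C@H]1Cc1ccccc1)N1C(=O)OC[C@H]1Cc1ccccc1 | intermediate
8 | (3S,4S)-3,4-bis[3,4-bis(benzyloxy)phenyl]hexanediperoxoic acid | OOC(=O)C[C@H](c1ccc(OCc2ccccc2)c(OCc2ccccc2)c1)[C@@H](c1ccc(OCc2ccccc2)c(OCc2ccccc2)c1)CC(=O)OO | intermediate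
9 | (3S,4S)-3,4-bis[3,4-bis(benzyloxy)phenyl]hexanedioic acid | O=C(O)C[C@H](c1ccc(OCc2ccccc2)c(OCc2ccccc2)c1)[C@@H](c1ccc(OCc2ccccc2)c(OCc2ccccc2)c1)CC(=O)O | intermediate
10 | di-tert-butyl (3S,4S)-3,4-bis[3,4-bis(benzyloxy)phenyl]hexanedioate | CC(C)(C)OC(=O)C[C@H](c1ccc(OCc2ccccc2)c(OCc2ccccc2)c1)[C@@H](c1ccc(OCc2ccccc2)c(OCc2ccccc2)c1)CC(=O)OC(C)(C)C | intermediate
11 | bis(O-trimethylsilyl ketene acetal) of 10, configuration at the two aryl-bearing carbons as in 10 | CC(C)(C)OC(O[Si](C)(C)C)=C[C@H](c1ccc(OCc2ccccc2)c(OCc2ccccc2)c1)[C@@H](c1ccc(OCc2ccccc2)c(OCc2ccccc2)c1)C=C(O[Si](C)(C)C)OC(C)(C)C | intermediate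
12 | di-tert-butyl (3S,4S)-2,5-dibromo-3,4-bis[3,4-bis(benzyloxy)phenyl]hexanedioate (C2/C5 epimers) | CC(C)(C)OC(=O)C(Br)[C@H](c1ccc(OCc2ccccc2)c(OCc2ccccc2)c1)[C@@H](c1ccc(OCc2ccccc2)c(OCc2ccccc2)c1)C(Br)C(=O)OC(C)(C)C | intermediate
13 | di-tert-butyl (3S,4S)-3,4-bis[3,4-bis(benzyloxy)phenyl]thiolane-2,5-dicarboxylate (C2/C5 epimers) | CC(C)(C)OC(=O)C1SC(C(=O)OC(C)(C)C)[C@H](c2ccc(OCc3ccccc3)c(OCc3ccccc3)c2)[C@H]1c1ccc(OCc2ccccc2)c(OCc2ccccc2)c1 | intermediate
14 | di-tert-butyl (3S,4S)-3,4-bis[3,4-bis(benzyloxy)phenyl]thiolane-2,5-dicarboxylate 1-oxide | CC(C)(C)OC(=O)C1S(=O)C(C(=O)OC(C)(C)C)[C@H](c2ccc(OCc3ccccc3)c(OCc3ccccc3)c2)[C@H]1c1ccc(OCc2ccccc2)c(OCc2ccccc2)c1 | intermediate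
15 | di-tert-butyl (3S,4S)-3,4-bis[3,4-bis(benzyloxy)phenyl]thiolane-2,5-dicarboxylate 1,1-dioxide (C2/C5 epimers) | CC(C)(C)OC(=O)C1S(=O)(=O)C(C(=O)OC(C)(C)C)[C@H](c2ccc(OCc3ccccc3)c(OCc3ccccc3)c2)[C@H]1c1ccc(OCc2ccccc2)c(OCc2ccccc2)c1 | intermediate
16 | di-tert-butyl (3S,4S)-2-bromo-3,4-bis[3,4-bis(benzyloxy)phenyl]thiolane-2,5-dicarboxylate 1,1-dioxide | CC(C)(C)OC(=O)C1(Br)S(=O)(=O)C(C(=O)OC(C)(C)C)[C@H](c2ccc(OCc3ccccc3)c(OCc3ccccc3)c2)[C@H]1c1ccc(OCc2ccccc2)c(OCc2ccccc2)c1 | intermediate
17 | di-tert-butyl (2S,3S)-2,3-bis[3,4-bis(benzyloxy)phenyl]-5-thiabicyclo[2.1.0]pentane-1,4-dicarboxylate 5,5-dioxide (cis-fused episulfone) | CC(C)(C)OC(=O)C12S(=O)(=O)C1(C(=O)OC(C)(C)C)[C@H](c1ccc(OCc3ccccc3)c(OCc3ccccc3)c1)[C@H]2c1ccc(OCc2ccccc2)c(OCc2ccccc2)c1 | intermediate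
18 | di-tert-butyl (3S,4S)-3,4-bis[3,4-bis(benzyloxy)phenyl]cyclobut-1-ene-1,2-dicarboxylate | CC(C)(C)OC(=O)C1=C(C(=O)OC(C)(C)C)[C@H](c2ccc(OCc3ccccc3)c(OCc3ccccc3)c2)[C@H]1c1ccc(OCc2ccccc2)c(OCc2ccccc2)c1 | intermediate
19 | di-tert-butyl (1R,2R,3R,4R)-3,4-bis[3,4-bis(benzyloxy)phenyl]cyclobutane-1,2-dicarboxylate | CC(C)(C)OC(=O)[C@H]1[C@H](C(=O)OC(C)(C)C)[C@H](c2ccc(OCc3ccccc3)c(OCc3ccccc3)c2)[C@H]1c1ccc(OCc2ccccc2)c(OCc2ccccc2)c1 | intermediate
20 | (1R,2R,3R,4R)-3,4-bis[3,4-bis(benzyloxy)phenyl]cyclobutane-1,2-dicarboxylic acid | O=C(O)[C@H]1[C@H](C(=O)O)[C@H](c2ccc(OCc3ccccc3)c(OCc3ccccc3)c2)[C@H]1c1ccc(OCc2ccccc2)c(OCc2ccccc2)c1 | intermediate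
21 | sodium (R)-3-(3,4-dihydroxyphenyl)-2-hydroxypropanoate | [Na+].[O-]C(=O)[C@H](O)Cc1ccc(O)c(O)c1 | starting material
22 | benzyl (R)-3-[3,4-bis(benzyloxy)phenyl]-2-hydroxypropanoate | O=C(OCc1ccccc1)[C@H](O)Cc1ccc(OCc2ccccc2)c(OCc2ccccc2)c1 | intermediate
23 | bis[(R)-1-(benzyloxy)-3-[3,4-bis(benzyloxy)phenyl]-1-oxopropan-2-yl] (1R,2R,3R,4R)-3,4-bis[3,4-bis(benzyloxy)phenyl]cyclobutane-1,2-dicarboxylate | O=C(O[C@H](Cc1ccc(OCc2ccccc2)c(OCc2ccccc2)c1)C(=O)OCc1ccccc1)[C@H]1[C@H](C(=O)O[C@H](Cc2ccc(OCc3ccccc3)c(OCc3ccccc3)c2)C(=O)OCc2ccccc2)[C@H](c2ccc(OCc3ccccc3)c(OCc3ccccc3)c2)[C@H]1c1ccc(OCc2ccccc2)c(OCc2ccccc2)c1 | intermediate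
24 | bis[(R)-1-carboxy-2-(3,4-dihydroxyphenyl)ethyl] (1R,2R,3R,4R)-3,4-bis(3,4-dihydroxyphenyl)cyclobutane-1,2-dicarboxylate | O=C(O[C@H](Cc1ccc(O)c(O)c1)C(=O)O)[C@H]1[C@H](C(=O)O[C@H](Cc2ccc(O)c(O)c2)C(=O)O)[C@H](c2ccc(O)c(O)c2)[C@H]1c1ccc(O)c(O)c1 | target

## Step count and risks

Total: 14 steps. Longest linear sequence: 13 steps (1–11, 13, 14, from **1** to **24**); step 12 is the one-step branch to **22**.

**Step 9 (key step).**
- Risk: a second bromination at C5 may outrun ring closure and leave a sulfone with no α-hydrogen. The 1,3-displacement by a doubly stabilised carbanion at a fully substituted carbon may be slow. Once **18** is formed, base may move the double bond into conjugation with an aryl group, or the ring may open thermally.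
- Fallback (from **12**, returning at **18**): the C1–C2 bond is made by carbanion alkylation instead of sulfur extrusion. NaH in THF–DMF at 0 °C deprotonates a bromine-bearing α-carbon of **12**, and the bromo-enolate displaces the second bromide (4-exo-tet) to give di-tert-butyl 1-bromo-3,4-bis[3,4-bis(benzyloxy)phenyl]cyclobutane-1,2-dicarboxylate F1. Loss of HBr from F1 toward the remaining ester α-hydrogen gives **18**. This is the known passage from α,α′-dibromoadipates to cyclobutene-1,2-dicarboxylates.

**Step 10.**
- Risk: poor facial selectivity in the second protonation (delivery away from the newly set ester instead of away from the aryl group), or ring opening at the radical-anion stage before protonation.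

**Step 3.**
- Risk: simple conjugate reduction in place of coupling, attack of a samarium enolate on the second imide carbonyl (Dieckmann-type closure), or face selectivity lower than the chelate model predicts.
- Fallback (from **3**, returning at **9**): auxiliary control is replaced by resolution. Esterification (MeOH, H2SO4) gives methyl (E)-3-[3,4-bis(benzyloxy)phenyl]prop-2-enoate F2. Hydrodimerisation with SmI2, HMPA and t-BuOH gives racemic dimethyl (3S*,4S*)-3,4-bis[3,4-bis(benzyloxy)phenyl]hexanedioate F3. Saponification with LiOH gives racemic (3S*,4S*)-3,4-bis[3,4-bis(benzyloxy)phenyl]hexanedioic acid F4. Crystallisation of its diastereomeric salts with (R)-1-phenylethylamine gives **9**, whose configuration is then assigned by comparison with material from step 4 or by crystallography.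

**Step 7.**
- Risk: E2 loss of HBr toward the benzylic hydrogens, attack of sulfide on bromine with reductive debromination, or intermolecular thioether formation in place of ring closure.
- Fallback (from **10**, returning at **13**): the polarity is reversed and sulfur enters as the electrophile. The bis-enolate of **10** (LiN(i-Pr)2, 2.2 equiv, THF, −78 °C) is added to bis(phenylsulfonyl) sulfide. The first sulfenylation gives an α-thiosulfonate and the second enolate closes the five-membered ring on sulfur with loss of sulfinate, giving **13** directly. No new isolated compound lies on this path.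

**Step 13.**
- Risk: epimerisation of C1/C2 in the activated acyl intermediate toward the all-trans diester, and slow acylation of the hindered alcohol with rearrangement of the O-acylisourea.
- Fallback (from **22** and **20**, returning at **23**): the ester bond is made by alkylating the carboxylate instead of acylating the alcohol. Mitsunobu reaction of **22** with chloroacetic acid (PPh3, diisopropyl azodicarboxylate) gives benzyl (S)-3-[3,4-bis(benzyloxy)phenyl]-2-(chloroacetoxy)propanoate F5. Thiourea and NaHCO3 in ethanol remove the chloroacetate to give benzyl (S)-3-[3,4-bis(benzyloxy)phenyl]-2-hydroxypropanoate F6. A second Mitsunobu reaction of F6 with diacid **20** inverts the carbinol carbon again and gives **23** with (R) arms. The carboxyl groups of **20** are never activated, so C1/C2 cannot epimerise.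

## Further compounds

F1 | step 9 | di-tert-butyl 1-bromo-3,4-bis[3,4-bis(benzyloxy)phenyl]cyclobutane-1,2-dicarboxylate (aryl-bearing carbons as in 18, C1/C2 unassigned) | CC(C)(C)OC(=O)C1(Br)C(C(=O)OC(C)(C)C)[C@H](c2ccc(OCc3ccccc3)c(OCc3ccccc3)c2)[C@H]1c1ccc(OCc2ccccc2)c(OCc2ccccc2)c1
F2 | step 3 | methyl (E)-3-[3,4-bis(benzyloxy)phenyl]prop-2-enoate | COC(=O)/C=C/c1ccc(OCc2ccccc2)c(OCc2ccccc2)c1
F3 | step 3 | racemic dimethyl (3S*,4S*)-3,4-bis[3,4-bis(benzyloxy)phenyl]hexanedioate (one enantiomer drawn) | COC(=O)C[C@H](c1ccc(OCc2ccccc2)c(OCc2ccccc2)c1)[C@@H](c1ccc(OCc2ccccc2)c(OCc2ccccc2)c1)CC(=O)OC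
F4 | step 3 | racemic (3S*,4S*)-3,4-bis[3,4-bis(benzyloxy)phenyl]hexanedioic acid (one enantiomer drawn) | O=C(O)C[C@H](c1ccc(OCc2ccccc2)c(OCc2ccccc2)c1)[C@@H](c1ccc(OCc2ccccc2)c(OCc2ccccc2)c1)CC(=O)O
F0 | step 7 | none | none
F5 | step 13 | benzyl (S)-3-[3,4-bis(benzyloxy)phenyl]-2-(chloroacetoxy)propanoate | O=C(CCl)O[C@@H](Cc1ccc(OCc2ccccc2)c(OCc2ccccc2)c1)C(=O)OCc1ccccc1
F6 | step 13 | benzyl (S)-3-[3,4-bis(benzyloxy)phenyl]-2-hydroxypropanoate | O[C@@H](Cc1ccc(OCc2ccccc2)c(OCc2ccccc2)c1)C(=O)OCc1ccccc1
A1 | alternative 1 | (1R,2R,3R,4R)-3,4-bis[3,4-bis(benzyloxy)phenyl]-N1,N2-di(quinolin-8-yl)cyclobutane-1,2-dicarboxamide | O=C(Nc1cccc2cccnc12)[C@H]1[C@H](C(=O)Nc2cccc3cccnc23)[C@H](c2ccc(OCc3ccccc3)c(OCc3ccccc3)c2)[C@H]1c1ccc(OCc2ccccc2)c(OCc2ccccc2)c1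
A2 | alternative 1 | (1R,2R)-N1,N2-di(quinolin-8-yl)cyclobutane-1,2-dicarboxamide | O=C(Nc1cccc2cccnc12)[C@H]1[C@H](C(=O)Nc2cccc3cccnc23)CC1
A3 | alternative 1 | 1,2-bis(benzyloxy)-4-iodobenzene | Ic1ccc(OCc2ccccc2)c(OCc2ccccc2)c1
A4 | alternative 2 | bis[(R)-1-(benzyloxy)-3-[3,4-bis(benzyloxy)phenyl]-1-oxopropan-2-yl] 3,4-bis[4,5-bis(tert-butyldimethylsilyloxy)cyclohexa-1,4-dien-1-yl]cyclobutane-1,2-dicarboxylate (ring configuration as in 23) | O=C(O[C@H](Cc1ccc(OCc2ccccc2)c(OCc2ccccc2)c1)C(=O)OCc1ccccc1)[C@H]1[C@H](C(=O)O[C@H](Cc2ccc(OCc3ccccc3)c(OCc3ccccc3)c2)C(=O)OCc2ccccc2)[C@H](C2=CCC(O[Si](C)(C)C(C)(C)C)=C(O[Si](C)(C)C(C)(C)C)C2)[C@H]1C1=CCC(O[Si](C)(C)C(C)(C)C)=C(O[Si](C)(C)C(C)(C)C)C1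
A5 | alternative 2 | bis[(R)-1-(benzyloxy)-3-[3,4-bis(benzyloxy)phenyl]-1-oxopropan-2-yl] 3,4-diethynylcyclobutane-1,2-dicarboxylate (ring configuration as in 23) | O=C(O[C@H](Cc1ccc(OCc2ccccc2)c(OCc2ccccc2)c1)C(=O)OCc1ccccc1)[C@H]1[C@H](C(=O)O[C@H](Cc2ccc(OCc3ccccc3)c(OCc3ccccc3)c2)C(=O)OCc2ccccc2)[C@H](C#C)[C@H]1C#C
A6 | alternative 2 | 2,3-bis(tert-butyldimethylsilyloxy)buta-1,3-diene | C=C(O[Si](C)(C)C(C)(C)C)C(=C)O[Si](C)(C)C(C)(C)C
A7 | alternative 3 | C2-symmetric cyclobutane 1,2-diester 3,4-diacid carrying both protected arms (cis,trans,cis; ring configuration as in 23) | O=C(O[C@H](Cc1ccc(OCc2ccccc2)c(OCc2ccccc2)c1)C(=O)OCc1ccccc1)[C@H]1[C@H](C(=O)O[C@H](Cc2ccc(OCc3ccccc3)c(OCc3ccccc3)c2)C(=O)OCc2ccccc2)[C@H](C(=O)O)[C@H]1C(=O)O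
A8 | alternative 3 | cis,trans,cis-cyclobutane-1,2,3,4-tetracarboxylic 1,2:3,4-dianhydride (meso) | O=C1OC(=O)[C@H]2[C@@H]1[C@@H]1C(=O)OC(=O)[C@@H]12
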